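## Retrosynthetic overview

1. The target (the ring-B mono-acetate of sulochrin) comes from its bis(benzyl ether) by hydrogenolysis; the aryl acetate is already in place.
2. Key disconnection (new step): the diaryl ketone C–C bond and the ring-B acetate C–O bond are cut together, giving a ring-A potassium carboxylate, 3-(benzyloxy)-5-methylbenzyne and Ac2O (aryne 1,2-aroyl-acetoxylation).
3. The ring-A acid comes from methyl 3,5-bis(benzyloxy)benzoate by Vilsmeier formylation, chelation-controlled mono-debenzylation, O-methylation and Pinnick oxidation.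
4. The aryne precursor (2-silylaryl triflate) comes from orcinol by mono-benzylation, carbamate formation, directed ortho-silylation and triflation.
5. No ring is formed: both benzene rings are bought and joined at the ketone (convergent, 4 + 4 + 2 steps).

Assumption: the target has no stereocentre and no configurationally stable axis, so "single enantiomer" is taken to mean the achiral compound itself.

## Route

Step 1
Reactants: 1 methyl 3,5-bis(benzyloxy)benzoate
Product: 3 methyl 3,5-bis(benzyloxy)-2-formylbenzoate, via iminium chloride 2 (not isolated)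
Conditions: POCl3, DMF, 0 → 75 °C; then ice-water
Reagents that add atoms: N,N-dimethylformamide CN(C)C=O; water O
Why: Vilsmeier–Haack formylation, where the chloroiminium ion attacks C2 (ortho to one OBn, para to the other, as with 3,5-dimethoxybenzoates) in preference to the doubly flanked C4, and water hydrolyses iminium 2.

Step 2
Reactants: 3 methyl 3,5-bis(benzyloxy)-2-formylbenzoate
Product: 4 methyl 5-(benzyloxy)-2-formyl-3-hydroxybenzoate
Conditions: MgBr2·OEt2 (3 equiv), toluene–Et2O, 80 °C; then 1 M HCl
Reagents that add atoms: none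
Why: Chelation-controlled ether cleavage, in which Mg(II) held between the formyl oxygen and the ortho ether oxygen activates only the 3-O-benzyl group to SN2 attack by bromide, leaving the para OBn untouched.

Step 3
Reactants: 4 methyl 5-(benzyloxy)-2-formyl-3-hydroxybenzoate
Product: 5 methyl 5-(benzyloxy)-2-formyl-3-methoxybenzoate
Conditions: MeI, K2CO3, DMF, rt
Reagents that add atoms: iodomethane CI
Why: Williamson O-methylation of the only free phenol.

Step 4
Reactants: 5 methyl 5-(benzyloxy)-2-formyl-3-methoxybenzoate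
Product: 6 4-(benzyloxy)-2-methoxy-6-(methoxycarbonyl)benzoic acid
Conditions: NaClO2, NaH2PO4, 2-methyl-2-butene, t-BuOH–THF–H2O, rt
Reagents that add atoms: sodium chlorite [Na+].[O-]Cl=O
Why: Pinnick oxidation converts hindered aryl aldehydes to acids without touching benzyl ethers or the methyl ester, and the alkene scavenges HOCl so the electron-rich ring is not chlorinated.

Step 5
Reactants: 7 orcinol (5-methylbenzene-1,3-diol)
Product: 8 3-(benzyloxy)-5-methylphenol
Conditions: BnBr (1.0 equiv), K2CO3, acetone, reflux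
Reagents that add atoms: benzyl bromide BrCc1ccccc1
Why: Williamson mono-etherification of a symmetrical diphenol; it is statistical, so the dibenzyl ether and recovered orcinol are separated and recycled.

Step 6
Reactants: 8 3-(benzyloxy)-5-methylphenol
Product: 9 3-(benzyloxy)-5-methylphenyl isopropylcarbamate
Conditions: i-PrNCO, Et3N (cat.), CH2Cl2, rt
Reagents that add atoms: isopropyl isocyanate CC(C)N=C=O
Why: Base-catalysed addition of the phenol to the isocyanate (carbamoylation) installs a directing group that can later be removed under mild conditions.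

Step 7
Reactants: 9 3-(benzyloxy)-5-methylphenyl isopropylcarbamate
Product: 13 3-(benzyloxy)-5-methyl-2-(trimethylsilyl)phenyl isopropylcarbamate, via N-TBS carbamate 10 (not isolated), via aryllithium 11 (not isolated), via N-TBS C-TMS carbamate 12 (not isolated)
Conditions: TBSOTf, TMEDA, Et2O, 0 °C → rt; n-BuLi, TMEDA, −78 °C; TMSCl, −78 °C → rt; aq. NaHSO4
Reagents that add atoms: chlorotrimethylsilane C[Si](C)(C)Cl
Why: Directed ortho-metalation (Snieckus–Hoppe type), where in-flask N-silylation masks the N–H, lithiation occurs at C2 between the two cooperating oxygen directing groups, TMSCl traps the anion, and acidic work-up removes the N-silyl group.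

Step 8
Reactants: 13 3-(benzyloxy)-5-methyl-2-(trimethylsilyl)phenyl isopropylcarbamate
Product: 15 3-(benzyloxy)-5-methyl-2-(trimethylsilyl)phenyl trifluoromethanesulfonate, via silylphenol 14 (not isolated)
Conditions: Et2NH, DBU, MeCN, 40 °C; then PhNTf2, rt
Reagents that add atoms: N-phenylbis(trifluoromethanesulfonimide) O=S(=O)(N(c1ccccc1)S(=O)(=O)C(F)(F)F)C(F)(F)F
Why: E1cB cleavage of the N-monosubstituted carbamate (the isocyanate is scavenged by Et2NH) followed by mild O-triflation of the phenoxide gives the Kobayashi aryne precursor without protodesilylation.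

Step 9
Reactants: 6 4-(benzyloxy)-2-methoxy-6-(methoxycarbonyl)benzoic acid; 15 3-(benzyloxy)-5-methyl-2-(trimethylsilyl)phenyl trifluoromethanesulfonate
Product: 20 methyl 2-[2-(acetyloxy)-6-(benzyloxy)-4-methylbenzoyl]-5-(benzyloxy)-3-methoxybenzoate, via potassium carboxylate 16 (not isolated), via aryne 17 (not isolated), via arylpotassium 18 (not isolated), via potassium phenoxide 19 (not isolated)
Conditions: 6, KH, THF, 0 °C; then 15 (1.2 equiv), KF, 18-crown-6, THF, 0 °C → rt; then Ac2O, DMAP (cat.), rt
Reagents that add atoms: acetic anhydride CC(=O)OC(C)=O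
Why: Proposed new method: three-component aryne 1,2-aroyl-acetoxylation; the carboxylate oxygen of 16 adds to the distal carbon C1 of the unsymmetrical 3-alkoxyaryne 17 (this places the carbanion at C2 next to the inductively stabilising OBn), arylpotassium 18 attacks its own ester carbonyl through a four-membered transition state (1,3 O→C acyl shift, favoured by formation of the chelated phenoxide 19 and by the absence of a proton source in THF), and 19 is acetylated in the flask, so one operation forms the tetra-ortho-substituted diaryl ketone C–C bond between the two ring-B oxygens and leaves them differentiated (OAc versus OBn); closest known reaction type: aryne σ-insertion into the C–O bond of carboxylic acids giving o-hydroxyaryl ketones, together with the anionic Fries rearrangement, neither shown for a 2,6-disubstituted ester-bearing benzoate, for a tetra-ortho-substituted benzophenone or with in-flask O-acylation of the phenoxide.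

Step 10
Reactants: 20 methyl 2-[2-(acetyloxy)-6-(benzyloxy)-4-methylbenzoyl]-5-(benzyloxy)-3-methoxybenzoate
Product: 21 penibenzophenone C, methyl 2-[2-(acetyloxy)-6-hydroxy-4-methylbenzoyl]-5-hydroxy-3-methoxybenzoate
Conditions: H2 (1 atm), 10% Pd/C, EtOAc, rt
Reagents that add atoms: none
Why: Catalytic hydrogenolysis of the two aryl benzyl ethers in a non-nucleophilic solvent spares the aryl acetate, the methyl ester and the hindered, hydrogen-bonded diaryl ketone, and any acetyl shift between the two ring-B oxygens would be degenerate.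

## Compound list

1 | methyl 3,5-bis(benzyloxy)benzoate | COC(=O)c1cc(OCc2ccccc2)cc(OCc2ccccc2)c1 | starting material
2 | N-[2,4-bis(benzyloxy)-6-(methoxycarbonyl)benzylidene]-N-methylmethanaminium chloride (not isolated) | COC(=O)c1cc(OCc2ccccc2)cc(OCc2ccccc2)c1C=[N+](C)C.[Cl-] | intermediate
3 | methyl 3,5-bis(benzyloxy)-2-formylbenzoate | COC(=O)c1cc(OCc2ccccc2)cc(OCc2ccccc2)c1C=O | intermediate
4 | methyl 5-(benzyloxy)-2-formyl-3-hydroxybenzoate | COC(=O)c1cc(OCc2ccccc2)cc(O)c1C=O | intermediate
5 | methyl 5-(benzyloxy)-2-formyl-3-methoxybenzoate | COC(=O)c1cc(OCc2ccccc2)cc(OC)c1C=O | intermediate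
6 | 4-(benzyloxy)-2-methoxy-6-(methoxycarbonyl)benzoic acid | COC(=O)c1cc(OCc2ccccc2)cc(OC)c1C(=O)O | intermediate
7 | orcinol (5-methylbenzene-1,3-diol) | Cc1cc(O)cc(O)c1 | starting material
8 | 3-(benzyloxy)-5-methylphenol | Cc1cc(O)cc(OCc2ccccc2)c1 | intermediate
9 | 3-(benzyloxy)-5-methylphenyl isopropylcarbamate | Cc1cc(OC(=O)NC(C)C)cc(OCc2ccccc2)c1 | intermediate
10 | 3-(benzyloxy)-5-methylphenyl N-(tert-butyldimethylsilyl)-N-isopropylcarbamate (not isolated) | Cc1cc(OC(=O)N(C(C)C)[Si](C)(C)C(C)(C)C)cc(OCc2ccccc2)c1 | intermediate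
11 | [2-(benzyloxy)-6-{[(tert-butyldimethylsilyl)(isopropyl)carbamoyl]oxy}-4-methylphenyl]lithium (not isolated) | Cc1cc(OC(=O)N(C(C)C)[Si](C)(C)C(C)(C)C)c([Li])c(OCc2ccccc2)c1 | intermediate
12 | 3-(benzyloxy)-5-methyl-2-(trimethylsilyl)phenyl N-(tert-butyldimethylsilyl)-N-isopropylcarbamate (not isolated) | Cc1cc(OC(=O)N(C(C)C)[Si](C)(C)C(C)(C)C)c([Si](C)(C)C)c(OCc2ccccc2)c1 | intermediate
13 | 3-(benzyloxy)-5-methyl-2-(trimethylsilyl)phenyl isopropylcarbamate | Cc1cc(OC(=O)NC(C)C)c([Si](C)(C)C)c(OCc2ccccc2)c1 | intermediate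
14 | 3-(benzyloxy)-5-methyl-2-(trimethylsilyl)phenol (not isolated) | Cc1cc(O)c([Si](C)(C)C)c(OCc2ccccc2)c1 | intermediate
15 | 3-(benzyloxy)-5-methyl-2-(trimethylsilyl)phenyl trifluoromethanesulfonate | Cc1cc(OS(=O)(=O)C(F)(F)F)c([Si](C)(C)C)c(OCc2ccccc2)c1 | intermediate
16 | potassium 4-(benzyloxy)-2-methoxy-6-(methoxycarbonyl)benzoate (not isolated) | COC(=O)c1cc(OCc2ccccc2)cc(OC)c1C(=O)[O-].[K+] | intermediate
17 | 3-(benzyloxy)-5-methylbenzyne (triple bond C1–C2, OBn on C3, methyl on C5; not isolated) | CC1=CC#CC(OCc2ccccc2)=C1 | intermediate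
18 | [2-(benzyloxy)-6-{[4-(benzyloxy)-2-methoxy-6-(methoxycarbonyl)benzoyl]oxy}-4-methylphenyl]potassium (not isolated) | COC(=O)c1cc(OCc2ccccc2)cc(OC)c1C(=O)Oc1cc(C)cc(OCc2ccccc2)c1[K] | intermediate
19 | potassium 3-(benzyloxy)-2-[4-(benzyloxy)-2-methoxy-6-(methoxycarbonyl)benzoyl]-5-methylphenolate (not isolated) | COC(=O)c1cc(OCc2ccccc2)cc(OC)c1C(=O)c1c([O-])cc(C)cc1OCc1ccccc1.[K+] | intermediate
20 | methyl 2-[2-(acetyloxy)-6-(benzyloxy)-4-methylbenzoyl]-5-(benzyloxy)-3-methoxybenzoate | COC(=O)c1cc(OCc2ccccc2)cc(OC)c1C(=O)c1c(OC(C)=O)cc(C)cc1OCc1ccccc1 | intermediate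
21 | penibenzophenone C, methyl 2-[2-(acetyloxy)-6-hydroxy-4-methylbenzoyl]-5-hydroxy-3-methoxybenzoate (achiral) | COC(=O)c1cc(O)cc(OC)c1C(=O)c1c(O)cc(C)cc1OC(C)=O | target

## Step count and risks

Total step count: 10.
Longest linear sequence: 6 steps (steps 1–4, 9, 10; the arm through steps 5–8, 9, 10 is equally long).

The three steps most likely to fail:

Step 9 (the proposed new step). Risks are:
- protonation of arylpotassium 18 before the acyl shift, giving only the aryl ester;
- attack of 18 on the neighbouring CO2Me of ring A through a seven-membered transition state, giving a dibenzoxepinedione of the wrong connectivity;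
- O-arylation of phenoxide 19 by a second aryne.

The fallback uses the known halogen–metal-exchange anionic Fries rearrangement. It still passes through an ortho-metalated aryl ester next to the CO2Me, so it avoids the aryne-specific risks but not the seven-membered pathway. It sets out from 13 and 6 and comes back at 20. Ipso-iododesilylation of 13 with ICl (CH2Cl2, 0 °C) gives 3-(benzyloxy)-2-iodo-5-methylphenyl isopropylcarbamate F1, and Et2NH/DBU (MeCN, 40 °C) releases 3-(benzyloxy)-2-iodo-5-methylphenol F2. Acid 6 is converted with (COCl)2 and catalytic DMF into methyl 5-(benzyloxy)-2-(chlorocarbonyl)-3-methoxybenzoate F3, which acylates F2 (Et3N, DMAP, CH2Cl2) to give methyl 5-(benzyloxy)-2-{[3-(benzyloxy)-2-iodo-5-methylphenoxy]carbonyl}-3-methoxybenzoate F4. Iodine–lithium exchange (n-BuLi, THF, −100 °C) gives [2-(benzyloxy)-6-{[4-(benzyloxy)-2-methoxy-6-(methoxycarbonyl)benzoyl]oxy}-4-methylphenyl]lithium F5, which undergoes the 1,3 O→C acyl shift to lithium 3-(benzyloxy)-2-[4-(benzyloxy)-2-methoxy-6-(methoxycarbonyl)benzoyl]-5-methylphenolate F6. Quenching with Ac2O gives 20.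

Step 7. Risks are competing α-lithiation of the benzyl ether (Wittig rearrangement) and incomplete N-silylation or lithiation. The fallback is the classical o-bromophenol/retro-Brook route to the same aryne precursor, which replaces deprotonation by fast bromine–lithium exchange. It sets out from 7 and comes back at 15, bypassing steps 5–8. Orcinol 7 with Br2 (3 equiv, CHCl3) gives 2,4,6-tribromo-5-methylbenzene-1,3-diol F7. Selective reductive removal of the 4- and 6-bromines with Na2SO3/NaOH (aq. MeOH), by analogy with the 2-bromoresorcinol preparation, gives 2-bromo-5-methylbenzene-1,3-diol F8. Mono-benzylation (BnBr 1.0 equiv, K2CO3, acetone) gives 3-(benzyloxy)-2-bromo-5-methylphenol F9, and HMDS (THF, reflux) gives [3-(benzyloxy)-2-bromo-5-methylphenoxy]trimethylsilane F10. n-BuLi (THF, −100 °C) gives [2-(benzyloxy)-4-methyl-6-(trimethylsilyloxy)phenyl]lithium F11, whose 1,3 O→C silyl shift gives lithium 3-(benzyloxy)-5-methyl-2-(trimethylsilyl)phenolate F12. Tf2O (−100 °C → rt) then gives 15.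

Step 2. Risks are loss of both benzyl groups, or sluggish cleavage because Mg(II) can also sit between the aldehyde and the ester. The fallback replaces selective mono-deprotection by global deprotection and regioselective re-protection. It sets out from 3 and comes back at 4. BCl3 with pentamethylbenzene (CH2Cl2, −78 °C) removes both benzyl groups to give methyl 2-formyl-3,5-dihydroxybenzoate F13. BnBr (1.0 equiv) with K2CO3 (1.0 equiv) in acetone at rt then benzylates only the more acidic 5-OH, which is not hydrogen-bonded to the aldehyde, giving 4.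

## Further compounds

F1 | step 9 | 3-(benzyloxy)-2-iodo-5-methylphenyl isopropylcarbamate | Cc1cc(OC(=O)NC(C)C)c(I)c(OCc2ccccc2)c1
F2 | step 9 | 3-(benzyloxy)-2-iodo-5-methylphenol | Cc1cc(O)c(I)c(OCc2ccccc2)c1
F3 | step 9 | methyl 5-(benzyloxy)-2-(chlorocarbonyl)-3-methoxybenzoate | COC(=O)c1cc(OCc2ccccc2)cc(OC)c1C(Cl)=O
F4 | step 9 | methyl 5-(benzyloxy)-2-{[3-(benzyloxy)-2-iodo-5-methylphenoxy]carbonyl}-3-methoxybenzoate | COC(=O)c1cc(OCc2ccccc2)cc(OC)c1C(=O)Oc1cc(C)cc(OCc2ccccc2)c1I
F5 | step 9 | [2-(benzyloxy)-6-{[4-(benzyloxy)-2-methoxy-6-(methoxycarbonyl)benzoyl]oxy}-4-methylphenyl]lithium | COC(=O)c1cc(OCc2ccccc2)cc(OC)c1C(=O)Oc1cc(C)cc(OCc2ccccc2)c1[Li]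
F6 | step 9 | lithium 3-(benzyloxy)-2-[4-(benzyloxy)-2-methoxy-6-(methoxycarbonyl)benzoyl]-5-methylphenolate | COC(=O)c1cc(OCc2ccccc2)cc(OC)c1C(=O)c1c([O-])cc(C)cc1OCc1ccccc1.[Li+]
F7 | step 7 | 2,4,6-tribromo-5-methylbenzene-1,3-diol | Cc1c(Br)c(O)c(Br)c(O)c1Br
F8 | step 7 | 2-bromo-5-methylbenzene-1,3-diol | Cc1cc(O)c(Br)c(O)c1
F9 | step 7 | 3-(benzyloxy)-2-bromo-5-methylphenol | Cc1cc(O)c(Br)c(OCc2ccccc2)c1
F10 | step 7 | [3-(benzyloxy)-2-bromo-5-methylphenoxy]trimethylsilane | Cc1cc(O[Si](C)(C)C)c(Br)c(OCc2ccccc2)c1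
F11 | step 7 | [2-(benzyloxy)-4-methyl-6-(trimethylsilyloxy)phenyl]lithium | Cc1cc(O[Si](C)(C)C)c([Li])c(OCc2ccccc2)c1
F12 | step 7 | lithium 3-(benzyloxy)-5-methyl-2-(trimethylsilyl)phenolate | Cc1cc([O-])c([Si](C)(C)C)c(OCc2ccccc2)c1.[Li+]
F13 | step 2 | methyl 2-formyl-3,5-dihydroxybenzoate | COC(=O)c1cc(O)cc(O)c1C=O
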